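**Assumption:** Vidalol B has no stereocentres and is achiral, so "single enantiomer" needs no stereocontrol; the route only has to deliver the given constitution. The route is planned from known reaction types and has not been run.

## Retrosynthetic overview
1. Vidalol B (9) ⇐ global O-demethylation of its heptamethyl ether 8 with BBr3.
2. 8 ⇐ twofold Friedel–Crafts benzylation of 2-bromo-1,3,5-trimethoxybenzene (6) with benzylic alcohol 5 at its only two free positions; the central bromine is bought in and blocks the third site.
3. 5 ⇐ vanillin (1) by dibromination (C5, then C6), O-methylation and aldehyde reduction.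
4. No ring is formed; all three benzene rings come from commercial aromatics, the outer rings being functionalised first and then joined to the central ring.

## Route

Step 1
Reactants: 1 vanillin
Product: 3 5,6-dibromovanillin, via 5-bromovanillin 2 (not isolated)
Conditions: Br2 (1.05 equiv), AcOH, rt; then Fe powder (cat.), Br2 (1.2 equiv), AcOH, rt
Reagents that add atoms: bromine, BrBr
Why: Electrophilic aromatic bromination; the free OH directs the first Br ortho to itself (C5), and FeBr3-activated Br2 then brominates C6, para to OMe, giving the 2,3-dibromo-4-hydroxy-5-methoxy pattern (no stereocentre).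

Step 2
Reactants: 3 5,6-dibromovanillin
Product: 4 2,3-dibromo-4,5-dimethoxybenzaldehyde
Conditions: MeI, K2CO3, DMF, rt
Reagents that add atoms: iodomethane, CI
Why: Williamson O-methylation of an acidic phenol (para-CHO, ortho-Br); aldehyde and aryl bromides are inert.

Step 3
Reactants: 4 2,3-dibromo-4,5-dimethoxybenzaldehyde
Product: 5 (2,3-dibromo-4,5-dimethoxyphenyl)methanol
Conditions: NaBH4, MeOH/THF, 0 °C → rt; H2O work-up
Reagents that add atoms: none
Why: Chemoselective hydride reduction of the aldehyde; aryl bromides and methyl ethers are untouched.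

Step 4
Reactants: 5 (2,3-dibromo-4,5-dimethoxyphenyl)methanol (2.2 equiv); 6 2-bromo-1,3,5-trimethoxybenzene (1.0 equiv)
Product: 8 vidalol B heptamethyl ether, via monobenzylated bromotrimethoxybenzene 7 (not isolated)
Conditions: TfOH (10 mol %), HFIP/CH2Cl2, 0 °C → rt
Reagents that add atoms: none
Why: Dehydrative double Friedel–Crafts benzylation; the para-methoxy-stabilised benzylic cation from 5 attacks the two equivalent free positions of 6 (each ortho/para to three OMe groups), so regiochemistry and degree of alkylation are fixed by the substitution pattern.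

Step 5
Reactants: 8 vidalol B heptamethyl ether
Product: 9 vidalol B
Conditions: BBr3 (12 equiv), CH2Cl2, −78 °C → rt; then H2O, 0 °C
Reagents that add atoms: none
Why: BBr3 ether cleavage (Lewis-acid activation, then SN2 attack of bromide on methyl) removes all seven aryl methyl ethers; aryl C–Br bonds and the diarylmethane C–C bonds survive, and no stereocentre is involved.

## Compound list
1 | vanillin (4-hydroxy-3-methoxybenzaldehyde) | O=Cc1ccc(O)c(OC)c1 | starting material
2 | 5-bromovanillin (3-bromo-4-hydroxy-5-methoxybenzaldehyde) | O=Cc1cc(Br)c(O)c(OC)c1 | intermediate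
3 | 5,6-dibromovanillin (2,3-dibromo-4-hydroxy-5-methoxybenzaldehyde) | O=Cc1cc(OC)c(O)c(Br)c1Br | intermediate
4 | 2,3-dibromo-4,5-dimethoxybenzaldehyde | O=Cc1cc(OC)c(OC)c(Br)c1Br | intermediate
5 | (2,3-dibromo-4,5-dimethoxyphenyl)methanol | OCc1cc(OC)c(OC)c(Br)c1Br | intermediate
6 | 2-bromo-1,3,5-trimethoxybenzene | COc1cc(OC)c(Br)c(OC)c1 | starting material
7 | 2-bromo-4-[(2,3-dibromo-4,5-dimethoxyphenyl)methyl]-1,3,5-trimethoxybenzene | COc1cc(Cc2c(OC)cc(OC)c(Br)c2OC)c(Br)c(Br)c1OC | intermediate
8 | 2-bromo-4,6-bis[(2,3-dibromo-4,5-dimethoxyphenyl)methyl]-1,3,5-trimethoxybenzene (vidalol B heptamethyl ether) | COc1cc(Cc2c(OC)c(Br)c(OC)c(Cc3cc(OC)c(OC)c(Br)c3Br)c2OC)c(Br)c(Br)c1OC | intermediate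
9 | vidalol B, 2-bromo-4,6-bis[(2,3-dibromo-4,5-dihydroxyphenyl)methyl]benzene-1,3,5-triol | Oc1cc(Cc2c(O)c(Br)c(O)c(Cc3cc(O)c(O)c(Br)c3Br)c2O)c(Br)c(Br)c1O | target

## Summary
Total step count: 5. Longest linear sequence: 5 steps (1 → 3 → 4 → 5 → 8 → 9); 6 is purchased.

## Steps most likely to fail, with fallbacks

**Step 4** is the riskiest. The second benzylation builds a hexasubstituted ring, the acid could cause loss or migration of the central bromine in 6, and 5 could self-condense. The fallback sets out from 5 and introduces the central bromine last. Two equivalents of 5 are condensed with the more nucleophilic, bromine-free 1,3,5-trimethoxybenzene F1 (AlCl3, CH2Cl2, 0 °C → rt). This gives 2,4-bis[(2,3-dibromo-4,5-dimethoxyphenyl)methyl]-1,3,5-trimethoxybenzene F2, which is separated from mono- and tris-benzylated material by chromatography. The single remaining central C–H, far more activated than the outer-ring C–H, is then brominated with NBS (1.0 equiv, MeCN, 0 °C). The fallback comes back to the route at 8.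

**Step 5** is the second risk. Sevenfold demethylation may stall, and HBr/BBr3 may protodebrominate the bromophloroglucinol ring or reverse the Friedel–Crafts bonds in the very electron-rich, air-sensitive product. The fallback sets out from 5 and 6 and deprotects before the C–C coupling. BBr3 on 5 cleaves both ethers and converts the benzylic OH into bromide, giving 3,4-dibromo-5-(bromomethyl)benzene-1,2-diol F3. BBr3 on 6 gives 2-bromobenzene-1,3,5-triol F4. F4 and 2.1 equiv of F3 are then stirred in HFIP at rt without added acid. The 4-hydroxybenzyl bromide ionises through its p-quinone methide and C-benzylates the two free positions of F4. The fallback comes back to the route at 9, so the final product never sees BBr3.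

**Step 1** is the third risk. The one-pot dibromination of a free phenolic aldehyde can give over-bromination, ipso-bromodeformylation or some C2 regioisomer. The fallback sets out from 2, which is isolated by stopping after the first bromination. It is O-methylated first (MeI, K2CO3, DMF) to 3-bromo-4,5-dimethoxybenzaldehyde F5. The second bromine is then introduced on this non-phenolic, oxidation-resistant ether (Br2, Fe cat., AcOH), para to the 5-OMe group. The fallback comes back to the route at 4 and bypasses 3.

## Further compounds
F1 | step 4 | 1,3,5-trimethoxybenzene | COc1cc(OC)cc(OC)c1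
F2 | step 4 | 2,4-bis[(2,3-dibromo-4,5-dimethoxyphenyl)methyl]-1,3,5-trimethoxybenzene | COc1cc(Cc2c(OC)cc(OC)c(Cc3cc(OC)c(OC)c(Br)c3Br)c2OC)c(Br)c(Br)c1OC
F3 | step 5 | 3,4-dibromo-5-(bromomethyl)benzene-1,2-diol | Oc1cc(CBr)c(Br)c(Br)c1O
F4 | step 5 | 2-bromobenzene-1,3,5-triol | Oc1cc(O)c(Br)c(O)c1
F5 | step 1 | 3-bromo-4,5-dimethoxybenzaldehyde | O=Cc1cc(Br)c(OC)c(OC)c1
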